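## Retrosynthetic overview

1. Rings A–E and six stereocentres come intact from celastrol (1), used as its methyl ester pristimerin (2); no C–C bond is made anywhere.
2. C6 carbonyl: a C–O bond is made on the quinone methide, 2 to peroxide 3 to 6-oxopristimerol (4); the C8–H centre comes from α-face hydrogenation of C7=C8, giving catechol 5.
3. C9'–O bond: 4-allyl-2,6-dimethoxyphenol (6) is oxidised to vinyl quinone methide 7, which adds acetic acid to give (E)-sinapyl acetate (8).
4. Key disconnection: the two aryl ether C–O bonds of the dioxane ring, O2–C8' (5 + 8 to quinone methide 9) and then O3–C7' (9 to target 10), made in one oxidative [4+2] heterocoupling.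
5. Ring order: the 1,4-dioxane ring is the only ring formed, and it is closed last.

Assumption: celastrol (bulk isolate of Tripterygium wilfordii) is accepted as a commercial starting material; C1–C30 follow friedelane numbering, O2 and O3 are the oxygens on C2 and C3, and C7', C8', C9' are the benzylic, middle and acetoxymethyl carbons of the C6–C3 unit.

## Route

Step 1
Reactants: 1 celastrol
Product: 2 pristimerin (celastrol methyl ester)
Conditions: MeI (1.5 equiv), NaHCO3 (2 equiv), DMF, rt, 12 h
Reagents that add atoms: iodomethane CI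
Why: Chemoselective SN2 esterification: NaHCO3 ionises only the C29 acid, whose carboxylate is methylated while the hydrogen-bonded C3 enol of the quinone methide stays free, and no stereocentre is touched.

Step 2
Reactants: 2 pristimerin
Product: 4 6-oxopristimerol, via 6-(tert-butylperoxy)pristimerol 3 (not isolated)
Conditions: t-BuOOH (5.5 M in decane, 1.5 equiv), DBU (2.5 equiv), THF, 0 °C to rt, argon
Reagents that add atoms: tert-butyl hydroperoxide CC(C)(C)OO
Why: Proposed new method: tandem oxa-1,6-conjugate addition/Kornblum–DeLaMare fragmentation on a triterpenoid quinone methide, in which the tert-butylperoxide anion adds to C6 (the carbon of 2 that thiols and other soft nucleophiles attack) and re-aromatises ring A to catechol 3, after which DBU removes the benzylic–allylic C6–H with loss of tert-butoxide to leave the C6 ketone without any catechol protection; the closest known reaction types are 1,6-additions of hydroperoxides and thiols to para-quinone methides and the base-induced Kornblum–DeLaMare rearrangement of secondary benzylic peroxides; no stereocentre is formed.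

Step 3
Reactants: 4 6-oxopristimerol
Product: 5 7,8-dihydro-6-oxopristimerol (8α-H)
Conditions: H2 (4 bar), 10% Pd/C, EtOAc/MeOH 1:1, rt
Reagents that add atoms: none
Why: Heterogeneous catalytic hydrogenation (syn addition) of the C7=C8 enone: the β face of C8 is shielded by the syn-axial 9β- and 14β-methyl groups, so the alkene adsorbs on its α face and C8 receives an α hydrogen (trans to both methyls, as in the target), while the hindered, phenol-conjugated aryl ketone and the ester are left alone.

Step 4
Reactants: 6 4-allyl-2,6-dimethoxyphenol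
Product: 8 (E)-sinapyl acetate, via vinyl quinone methide 7 (not isolated)
Conditions: Ag2O (2.5 equiv), CH2Cl2, rt, 1 h, filter; then AcOH (10 equiv), NaOAc (0.5 equiv), 0 °C to rt
Reagents that add atoms: acetic acid CC(=O)O
Why: Two-electron phenol oxidation to the vinyl quinone methide followed by 1,8-conjugate addition of acetic acid at the terminal carbon; re-aromatisation and styrene conjugation make the linear cinnamyl acetate the thermodynamic adduct, and the s-trans diene of 7 gives the E alkene.

Step 5
Reactants: 5 7,8-dihydro-6-oxopristimerol; 8 (E)-sinapyl acetate (2 equiv, added over 6 h)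
Product: 10 CNP0076567.1 ((7'S,8'S)-trans-benzodioxane), via para-quinone methide ether 9 (not isolated)
Conditions: CuI (10 mol %), 1,5-diaza-cis-decalin (11 mol %, the enantiomer that gives (7'S,8'S)-10), O2 (1 atm), 4 Å MS, MeCN/ClCH2CH2Cl 1:1, 0 °C to rt
Reagents that add atoms: none
Why: Proposed new method: catalyst-controlled aerobic oxidative [4+2] heterocoupling of a catechol with a 4-hydroxycinnamyl ester, in which the hydroxo complex of divalent copper with the C2-symmetric diamine ionises and chelates the catechol (O2–H, para to the C6 carbonyl and unflanked, is the more acidic and less hindered site), inner-sphere electron transfer gives a copper-bound semiquinone whose O2 couples with C8' of the phenoxyl radical of 8 inside the chiral pocket (this sets C8' under catalyst control, because the triterpenoid stereocentres are too remote to bias it), the free O3–H of the resulting para-quinone methide 9 then closes the ring by oxa-1,6-addition to C7' with aryl and acetoxymethyl trans (the thermodynamic arrangement, which sets C7'), and O2 returns monovalent copper to the divalent state while itself ending as water, which carries off the two catechol hydrogens of 5; the closest known reaction types are the Ag2CO3-mediated biomimetic coupling of catechols with 4-hydroxycinnamyl alcohols to racemic trans-1,4-benzodioxanes, whose usual regiochemistry (the oxygen para to the carbonyl-bearing carbon bonds to C8') is followed here, and the copper–diaza-cis-decalin asymmetric aerobic coupling of chelating naphthols.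

## Compound list

1 | celastrol (3-hydroxy-2-oxo-24-nor-D:A-friedooleana-1(10),3,5,7-tetraen-29-oic acid) | OC(=O)[C@]1(C)CC[C@]2(C)CC[C@]3(C)C4=CC=C5C(C)=C(O)C(=O)C=C5[C@]4(C)CC[C@@]3(C)[C@@H]2C1 | starting material
2 | pristimerin (methyl ester of 1) | COC(=O)[C@]1(C)CC[C@]2(C)CC[C@]3(C)C4=CC=C5C(C)=C(O)C(=O)C=C5[C@]4(C)CC[C@@]3(C)[C@@H]2C1 | intermediate
3 | 6-(tert-butylperoxy)pristimerol (ring A catechol, C7=C8 retained; C6 configuration undefined and lost in the next event) | COC(=O)[C@]1(C)CC[C@]2(C)CC[C@]3(C)C4=CC(OOC(C)(C)C)c5c(cc(O)c(O)c5C)[C@]4(C)CC[C@@]3(C)[C@@H]2C1 | intermediate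
4 | 6-oxopristimerol (methyl 2,3-dihydroxy-6-oxo-24-nor-D:A-friedooleana-1,3,5(10),7-tetraen-29-oate) | COC(=O)[C@]1(C)CC[C@]2(C)CC[C@]3(C)C4=CC(=O)c5c(cc(O)c(O)c5C)[C@]4(C)CC[C@@]3(C)[C@@H]2C1 | intermediate
5 | 7,8-dihydro-6-oxopristimerol (8α-H, trans to the 9β- and 14β-methyls) | COC(=O)[C@]1(C)CC[C@]2(C)CC[C@]3(C)[C@H]4CC(=O)c5c(cc(O)c(O)c5C)[C@]4(C)CC[C@@]3(C)[C@@H]2C1 | intermediate
6 | 4-allyl-2,6-dimethoxyphenol | C=CCc1cc(OC)c(O)c(OC)c1 | starting material
7 | 4-allylidene-2,6-dimethoxycyclohexa-2,5-dien-1-one (vinyl quinone methide) | C=CC=C1C=C(OC)C(=O)C(OC)=C1 | intermediate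
8 | (E)-sinapyl acetate ((E)-3-(4-hydroxy-3,5-dimethoxyphenyl)prop-2-en-1-yl acetate) | CC(=O)OC/C=C/c1cc(OC)c(O)c(OC)c1 | intermediate
9 | para-quinone methide ether: 5 carrying on O2 the 1-acetoxy-3-(3,5-dimethoxy-4-oxocyclohexa-2,5-dien-1-ylidene)propan-2-yl group, O3–H free; C8' has the same spatial arrangement as in 10 (R by CIP because the priority order changes) | COC(=O)[C@]1(C)CC[C@]2(C)CC[C@]3(C)[C@H]4CC(=O)c5c(cc(O[C@@H](COC(C)=O)C=C6C=C(OC)C(=O)C(OC)=C6)c(O)c5C)[C@]4(C)CC[C@@]3(C)[C@@H]2C1 | intermediate
10 | CNP0076567.1: trans-1,4-benzodioxane with O3–C7'(S)(4-hydroxy-3,5-dimethoxyphenyl) and O2–C8'(S)(CH2OAc) on the 7,8-dihydro-6-oxopristimerol core | COC(=O)[C@]1(C)CC[C@]2(C)CC[C@]3(C)[C@H]4CC(=O)c5c(cc6c(c5C)O[C@@H](c5cc(OC)c(O)c(OC)c5)[C@H](COC(C)=O)O6)[C@]4(C)CC[C@@]3(C)[C@@H]2C1 | target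

## Step count and risks

Total step count: 5. Longest linear sequence: 4 steps (1, 2, 3, 5).

Most likely to fail, first: the new heterocoupling of step 5. The level and sense of induction at C8' are unproven (whichever diamine enantiomer delivers the drawn configuration is taken). Homodimerisation of 8, over-oxidation of the phenolic product and copper-mediated cleavage of the catechol can also compete. The fallback uses known chemistry and sets out from 5 and 8: Ag2CO3 (2.5 equiv) in benzene/acetone at 50 °C, the established biomimetic oxidative coupling, gives the trans-benzodioxane without control of absolute configuration at the new centres. The product is therefore a near 1:1 pair of 10 and the (7'R,8'R)-diastereomer of 10 F1, together with regioisomeric by-products. Preparative HPLC separates them and the route is rejoined at 10.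

Second: the peroxide addition/fragmentation of step 2. DBU also deprotonates the C3 enol of 2, which slows the 1,6-addition, and peroxide attack on the C2 carbonyl could cleave ring A. The fallback uses known chemistry and sets out from 2. NaBH4 in MeOH/THF at 0 °C reduces the quinone methide to the air-sensitive catechol pristimerol F2. This is acetylated in the same flask (Ac2O, pyridine, DMAP) to pristimerol diacetate F3. Allylic–benzylic oxidation of the C6 methylene (CrO3, 3,5-dimethylpyrazole, CH2Cl2, −20 °C) gives 6-oxopristimerol diacetate F4. K2CO3 in MeOH at 0 °C removes both aryl acetates and the route is rejoined at 4.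

Third: the hydrogenation of step 3. C8 lies between two quaternary carbons, so the enone may resist a metal surface, and forcing conditions endanger the aryl ketone. The fallback changes to a radical hydrogen-atom-transfer reduction on a protected substrate and sets out from 4. TBSCl and imidazole in DMF give 6-oxopristimerol bis(tert-butyldimethylsilyl) ether F5. Conjugate reduction with Mn(dpm)3 (10 mol %), PhSiH3 and t-BuOOH in i-PrOH at rt delivers the hydrogen atom to the less hindered α face of C8 and gives 7,8-dihydro-6-oxopristimerol bis(tert-butyldimethylsilyl) ether F6. TBAF/AcOH in THF at 0 °C frees the catechol and the route is rejoined at 5.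

## Further compounds

F1 | step 5 | (7'R,8'R)-diastereomer of 10 | COC(=O)[C@]1(C)CC[C@]2(C)CC[C@]3(C)[C@H]4CC(=O)c5c(cc6c(c5C)O[C@H](c5cc(OC)c(O)c(OC)c5)[C@@H](COC(C)=O)O6)[C@]4(C)CC[C@@]3(C)[C@@H]2C1
F2 | step 2 | pristimerol | COC(=O)[C@]1(C)CC[C@]2(C)CC[C@]3(C)C4=CCc5c(cc(O)c(O)c5C)[C@]4(C)CC[C@@]3(C)[C@@H]2C1
F3 | step 2 | pristimerol diacetate | COC(=O)[C@]1(C)CC[C@]2(C)CC[C@]3(C)C4=CCc5c(cc(OC(C)=O)c(OC(C)=O)c5C)[C@]4(C)CC[C@@]3(C)[C@@H]2C1
F4 | step 2 | 6-oxopristimerol diacetate | COC(=O)[C@]1(C)CC[C@]2(C)CC[C@]3(C)C4=CC(=O)c5c(cc(OC(C)=O)c(OC(C)=O)c5C)[C@]4(C)CC[C@@]3(C)[C@@H]2C1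
F5 | step 3 | 6-oxopristimerol bis(tert-butyldimethylsilyl) ether | COC(=O)[C@]1(C)CC[C@]2(C)CC[C@]3(C)C4=CC(=O)c5c(cc(O[Si](C)(C)C(C)(C)C)c(O[Si](C)(C)C(C)(C)C)c5C)[C@]4(C)CC[C@@]3(C)[C@@H]2C1
F6 | step 3 | 7,8-dihydro-6-oxopristimerol bis(tert-butyldimethylsilyl) ether | COC(=O)[C@]1(C)CC[C@]2(C)CC[C@]3(C)[C@H]4CC(=O)c5c(cc(O[Si](C)(C)C(C)(C)C)c(O[Si](C)(C)C(C)(C)C)c5C)[C@]4(C)CC[C@@]3(C)[C@@H]2C1
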